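**Strategy.** The cyclohexene ring is cut at the alkene C2=C3 and at the diol bond C5–C6 into two three-carbon pieces: C3–C4–C5 as hydroxyacetone and C6–C1–C2 as an achiral 2,2-disubstituted malonaldehyde. The key step exploits the oxygen at ring carbon C4, a latent ketone flanked by both new bonds. One amine-catalysed [3+3] annulation adds the hydroxylated α-carbon to one formyl group (C5–C6) and condenses the methyl group with the other (C2=C3). C5, C6 and the quaternary C1 are set by catalyst, enamine geometry and Felkin choice between the enantiotopic formyl groups. Reduction, benzoylation and deprotection finish the route.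

Key step: step 5

Locants used throughout: C1 = quaternary ring carbon (OH, CH2OBz), C2=C3 = alkene, C4 = CH(OBz), C5 and C6 = CH(OH), C7 = exocyclic CH2; O1, O4, O5, O6 are the oxygens on these carbons.

Assumption: O-tert-butyl-D-threonine is taken to deliver the (Z)-enamine of hydroxyacetone to the Si face of an aldehyde, the mirror image of the Re-face delivery by L-amino acid catalysts; the L-catalyst would be used if the sense proved opposite.

**Step 1**
Reactants: 1 ethyl glycolate; 2 vinylmagnesium bromide
Product: 3 3-(hydroxymethyl)penta-1,4-dien-3-ol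
Conditions: CH2=CHMgBr (3.3 equiv), THF, −20 °C → rt; aq. NH4Cl
Reagents that add atoms: none
Why: Twofold Grignard addition to the ester, after one equivalent has deprotonated the hydroxyl group, should give the tertiary divinyl carbinol; no stereocenter is formed.

**Step 2**
Reactants: 3 3-(hydroxymethyl)penta-1,4-dien-3-ol
Product: 4 2-ethenyl-2-hydroxybut-3-en-1-yl benzoate
Conditions: BzCl (1.05 equiv), pyridine, CH2Cl2, −20 → 0 °C
Reagents that add atoms: benzoyl chloride, O=C(Cl)c1ccccc1
Why: Selective acylation (esterification) should take the primary hydroxyl and leave the hindered tertiary one.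

**Step 3**
Reactants: 4 2-ethenyl-2-hydroxybut-3-en-1-yl benzoate
Product: 5 2-ethenyl-2-(triethylsilyloxy)but-3-en-1-yl benzoate
Conditions: TESOTf, 2,6-lutidine, CH2Cl2, −78 → 0 °C
Reagents that add atoms: triethylsilyl trifluoromethanesulfonate, CC[Si](CC)(CC)OS(=O)(=O)C(F)(F)F
Why: Silylation of the tertiary alcohol with a silyl triflate should protect the future α-hydroxyl of the dialdehyde against α-ketol rearrangement and hemiacetal oligomerisation.

**Step 4**
Reactants: 5 2-ethenyl-2-(triethylsilyloxy)but-3-en-1-yl benzoate
Product: 6 2-formyl-3-oxo-2-(triethylsilyloxy)propyl benzoate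
Conditions: O3, CH2Cl2, −78 °C; Me2S, −78 °C → rt; used at once
Reagents that add atoms: ozone, O=[O+][O-]
Why: Twofold ozonolysis with reductive work-up should give the non-enolisable dialdehyde, in which C1 is still a prochiral centre.

**Step 5**
Reactants: 6 2-formyl-3-oxo-2-(triethylsilyloxy)propyl benzoate; 7 hydroxyacetone
Product: 9 [(1R,5S,6S)-5,6-dihydroxy-4-oxo-1-(triethylsilyloxy)cyclohex-2-en-1-yl]methyl benzoate, via syn-aldol adduct 8 (not isolated)
Conditions: 7 (2 equiv), O-tert-butyl-D-threonine (20 mol%), NMP, 4 °C; then Bn2NH·CF3CO2H (30 mol%), 35 °C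
Reagents that add atoms: none
Why: Proposed new method: the primary amine of the catalyst condenses with 7 to the hydrogen-bonded (Z)-enamine, whose hydroxylated carbon adds to one formyl group of 6 (C5–C6, giving 8, which rests as its five-membered lactol), and the secondary ammonium salt then forms the methyl-side enamine, which adds to the second formyl group and loses water by E1cB (C2=C3). The closest known reaction types are the amino-acid-catalysed syn-aldol addition of hydroxyacetone to aldehydes and the amine-salt-mediated intramolecular aldol condensation of keto aldehydes; their union as a [3+3] annulation on a non-enolisable 2,2-disubstituted malonaldehyde, with differentiation of its two formyl groups, has not been shown. The cyclohexenone ring closes in a 6-(enolendo)-exo-trig aldol addition. C6 is set by the catalyst, whose D-configuration directs the enamine to the Si face of the formyl group; C5 is set by the (Z)-enamine geometry (syn adduct, trans diol in the ring) and, being α to the ketone, can still drift to the more stable trans-diequatorial arrangement; C1 is set by the choice between the enantiotopic formyl groups under polar Felkin–Anh control, with the silyloxy group anti to the incoming enamine, which passes the small second formyl group and not the benzoyloxymethyl group, so that O1 and O6 should come out trans. The step needs group selectivity between the two formyl groups and a single intermolecular addition: only one formyl group presents its Si face in the Felkin-preferred conformation, and lactol formation with the C5 hydroxyl should shield the second formyl group from a further intermolecular aldol addition while the irreversible ring closure drains the open form.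

**Step 6**
Reactants: 9 [(1R,5S,6S)-5,6-dihydroxy-4-oxo-1-(triethylsilyloxy)cyclohex-2-en-1-yl]methyl benzoate
Product: 10 [(1R,5S,6S)-5,6-(isopropylidenedioxy)-4-oxo-1-(triethylsilyloxy)cyclohex-2-en-1-yl]methyl benzoate
Conditions: 2-methoxypropene, PPTS (cat.), CH2Cl2, 0 °C → rt
Reagents that add atoms: 2-methoxypropene, COC(C)=C
Why: Kinetic acetalisation of the trans-diequatorial diol should give the trans-fused acetonide, which masks both hydroxyls and locks the half-chair for the reduction.

**Step 7**
Reactants: 10 [(1R,5S,6S)-5,6-(isopropylidenedioxy)-4-oxo-1-(triethylsilyloxy)cyclohex-2-en-1-yl]methyl benzoate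
Product: 11 [(1R,4S,5R,6S)-4-hydroxy-5,6-(isopropylidenedioxy)-1-(triethylsilyloxy)cyclohex-2-en-1-yl]methyl benzoate
Conditions: NaBH4, CeCl3·7H2O, MeOH, −78 °C
Reagents that add atoms: none
Why: Luche 1,2-reduction with axial hydride delivery, anti to the axial C5–H bond of the locked half-chair, should place the new C4 hydroxyl equatorial and trans to O5 (the change of the C5 descriptor to R is a priority change only).

**Step 8**
Reactants: 11 [(1R,4S,5R,6S)-4-hydroxy-5,6-(isopropylidenedioxy)-1-(triethylsilyloxy)cyclohex-2-en-1-yl]methyl benzoate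
Product: 12 [(1R,4S,5R,6S)-4-(benzoyloxy)-5,6-(isopropylidenedioxy)-1-(triethylsilyloxy)cyclohex-2-en-1-yl]methyl benzoate
Conditions: BzCl, pyridine, DMAP (cat.), CH2Cl2, 0 °C → rt
Reagents that add atoms: benzoyl chloride, O=C(Cl)c1ccccc1
Why: DMAP-catalysed acylation of the only free hydroxyl should install the allylic benzoate with retention at C4.

**Step 9**
Reactants: 12 [(1R,4S,5R,6S)-4-(benzoyloxy)-5,6-(isopropylidenedioxy)-1-(triethylsilyloxy)cyclohex-2-en-1-yl]methyl benzoate
Product: 13 kweichowenol B, [(1R,4S,5S,6S)-4-(benzoyloxy)-1,5,6-trihydroxycyclohex-2-en-1-yl]methyl benzoate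
Conditions: TFA/H2O/THF (2:1:2), 0 °C → rt
Reagents that add atoms: none
Why: Acid hydrolysis should cleave the strained trans-acetonide and the tertiary silyl ether in one global deprotection, under conditions that avoid base-induced benzoate migration.

**Compound list**

1 | ethyl glycolate | CCOC(=O)CO | starting material
2 | vinylmagnesium bromide | C=C[Mg]Br | starting material
3 | 3-(hydroxymethyl)penta-1,4-dien-3-ol | OCC(O)(C=C)C=C | intermediate
4 | 2-ethenyl-2-hydroxybut-3-en-1-yl benzoate | O=C(OCC(O)(C=C)C=C)c1ccccc1 | intermediate
5 | 2-ethenyl-2-(triethylsilyloxy)but-3-en-1-yl benzoate | O=C(OCC(O[Si](CC)(CC)CC)(C=C)C=C)c1ccccc1 | intermediate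
6 | 2-formyl-3-oxo-2-(triethylsilyloxy)propyl benzoate | O=C(OCC(O[Si](CC)(CC)CC)(C=O)C=O)c1ccccc1 | intermediate
7 | hydroxyacetone (1-hydroxypropan-2-one) | CC(=O)CO | starting material
8 | (2R,3S,4S)-2-formyl-3,4-dihydroxy-5-oxo-2-(triethylsilyloxy)hexyl benzoate (syn-aldol adduct, in equilibrium with its lactol) | O=C(OC[C@](O[Si](CC)(CC)CC)(C=O)[C@@H](O)[C@H](O)C(C)=O)c1ccccc1 | intermediate
9 | [(1R,5S,6S)-5,6-dihydroxy-4-oxo-1-(triethylsilyloxy)cyclohex-2-en-1-yl]methyl benzoate | O=C(OC[C@]1(O[Si](CC)(CC)CC)C=CC(=O)[C@@H](O)[C@@H]1O)c1ccccc1 | intermediate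
10 | [(1R,5S,6S)-5,6-(isopropylidenedioxy)-4-oxo-1-(triethylsilyloxy)cyclohex-2-en-1-yl]methyl benzoate (trans-fused acetonide) | O=C(OC[C@]1(O[Si](CC)(CC)CC)C=CC(=O)[C@H]2OC(C)(C)O[C@H]12)c1ccccc1 | intermediate
11 | [(1R,4S,5R,6S)-4-hydroxy-5,6-(isopropylidenedioxy)-1-(triethylsilyloxy)cyclohex-2-en-1-yl]methyl benzoate | O=C(OC[C@]1(O[Si](CC)(CC)CC)C=C[C@H](O)[C@H]2OC(C)(C)O[C@H]12)c1ccccc1 | intermediate
12 | [(1R,4S,5R,6S)-4-(benzoyloxy)-5,6-(isopropylidenedioxy)-1-(triethylsilyloxy)cyclohex-2-en-1-yl]methyl benzoate | O=C(OC[C@]1(O[Si](CC)(CC)CC)C=C[C@H](OC(=O)c2ccccc2)[C@H]3OC(C)(C)O[C@H]13)c1ccccc1 | intermediate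
13 | kweichowenol B, [(1R,4S,5S,6S)-4-(benzoyloxy)-1,5,6-trihydroxycyclohex-2-en-1-yl]methyl benzoate | O=C(OC[C@]1(O)C=C[C@H](OC(=O)c2ccccc2)[C@@H](O)[C@@H]1O)c1ccccc1 | target

**Step count and risks**

Total step count: 9. Longest linear sequence: 9 steps (from ethyl glycolate 1).

Steps most likely to fail:

1. Step 5 (Proposed new method). The enantiotopic formyl groups may be discriminated poorly, which would erode the configuration at C1. The 1,3-dialdehyde may lose a formyl group by retro-Claisen-type cleavage under amine catalysis. A second intermolecular aldol addition may compete, or the sequence may stall at the lactol. The fallback uses known chemistry and separates the two bond formations. It sets out from 5. Ozonolysis with one equivalent of ozone (Me2S work-up) should cleave one vinyl group and give racemic 2-ethenyl-2-formyl-2-(triethylsilyloxy)ethyl benzoate F1. The same amino-acid-catalysed syn-aldol addition of hydroxyacetone 7, now on a mono-aldehyde, should give two diastereomers that differ only at the quaternary carbon: (2R,3S,4S)-2-ethenyl-3,4-dihydroxy-5-oxo-2-(triethylsilyloxy)hexyl benzoate F2 and its (2S,3S,4S)-epimer F3, which are separated by chromatography. Ozonolysis of the vinyl group of F2 comes back to the route at 8, which is then closed to 9 with dibenzylammonium trifluoroacetate as a separate aldol condensation.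

2. Step 4. The electron-poor dialdehyde may be lost through hydration and oligomerisation, over-oxidation, or deformylation during ozonide reduction and isolation. The fallback sets out from 5. Ozonolysis with reductive NaBH4 work-up should give the storable 3-hydroxy-2-(hydroxymethyl)-2-(triethylsilyloxy)propyl benzoate F4. Twofold Swern oxidation ((COCl)2, DMSO, Et3N, −78 °C) in anhydrous medium directly before the annulation comes back to the route at 6.

3. Step 7. Hydride may enter from the other face of the enone (or add in conjugate fashion), so that the C4 hydroxyl ends cis to O5. The fallback sets C4 by SN2 inversion instead of by facial selection. It sets out from 10. The cis alcohol [(1R,4R,5R,6S)-4-hydroxy-5,6-(isopropylidenedioxy)-1-(triethylsilyloxy)cyclohex-2-en-1-yl]methyl benzoate F5 from such a reduction is esterified under Mitsunobu conditions (PPh3, diisopropyl azodicarboxylate, benzoic acid, THF, 0 °C). This should invert C4 and comes back to the route at 12, passing over step 8.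

**Further compounds**

F1 | step 5 | racemic 2-ethenyl-2-formyl-2-(triethylsilyloxy)ethyl benzoate | O=C(OCC(O[Si](CC)(CC)CC)(C=O)C=C)c1ccccc1
F2 | step 5 | (2R,3S,4S)-2-ethenyl-3,4-dihydroxy-5-oxo-2-(triethylsilyloxy)hexyl benzoate | O=C(OC[C@](O[Si](CC)(CC)CC)(C=C)[C@@H](O)[C@H](O)C(C)=O)c1ccccc1
F3 | step 5 | (2S,3S,4S)-2-ethenyl-3,4-dihydroxy-5-oxo-2-(triethylsilyloxy)hexyl benzoate | O=C(OC[C@@](O[Si](CC)(CC)CC)(C=C)[C@@H](O)[C@H](O)C(C)=O)c1ccccc1
F4 | step 4 | 3-hydroxy-2-(hydroxymethyl)-2-(triethylsilyloxy)propyl benzoate | O=C(OCC(CO)(CO)O[Si](CC)(CC)CC)c1ccccc1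
F5 | step 7 | [(1R,4R,5R,6S)-4-hydroxy-5,6-(isopropylidenedioxy)-1-(triethylsilyloxy)cyclohex-2-en-1-yl]methyl benzoate | O=C(OC[C@]1(O[Si](CC)(CC)CC)C=C[C@@H](O)[C@H]2OC(C)(C)O[C@H]12)c1ccccc1
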